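## Retrosynthetic overview

1. Late stage: acetonide hydrolysis, reduction of the C3 ester to CH2OH, and face-selective hydrogenation of a C4 benzylidene group (sets C4, frees both phenols) lead back to oxolane ester 23.
2. Key disconnection of the oxolane ring (O1, C2, C3, C4, C5): an enantioselective Pd-catalysed (3+2) cycloaddition joins aryl aldehyde 14 with an ester- and aryl-substituted trimethylenemethane (TMM) dipole made from allylic carbonate 20. C2–C3 forms first, then the ring closes at O1–C5.
3. Enabling feature: C5 is an unsubstituted OCH2 group on C4, C4 bears the benzylic carbon C7', and C3 bears the one-carbon arm C9. With C4=C7' as an exocyclic alkene, C5–C4–C7' is a π-allyl unit; with C9 as an ester, C3 is an acidic CH on its central carbon. C3/C4/C5/C7' is therefore a TMM unit and O1–C2 an aldehyde C=O.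
4. Aldehyde 14 carries the complete threo 8-O-4' side chain. It comes from an Evans syn-aldol reaction of an aryloxyacetyl imide with O-benzylvanillin, reduction, 1,3-dioxane formation (temporary ring, formed first) and Br → CHO. The oxolane is the second and last ring.
5. Donor 20 comes from a Horner–Wadsworth–Emmons reaction of a mixed phosphonosuccinate with O-benzylvanillin, chemoselective DIBAL-H reduction and Boc carbonate formation.

Key step: step 11

Assumption: no close precedent fixes the sense of induction of the phosphoramidite in step 11. The (S,S,S) ligand is written; its mirror image is to be used if a test with aldehyde 6 shows the opposite sense. Compounds 1, 2, 4, 6, 15 and 16 are taken as commercial.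

## Route

Step 1
Reactants: 1 4-bromo-2-methoxyphenol; 2 bromoacetic acid
Product: 3 2-(4-bromo-2-methoxyphenoxy)acetic acid
Conditions: NaOH, H2O, reflux; then HCl
Reagents that add atoms: none
Why: Williamson ether synthesis, in which the phenoxide displaces bromide from bromoacetate by SN2 and no stereocentre is involved.

Step 2
Reactants: 3 2-(4-bromo-2-methoxyphenoxy)acetic acid; 4 (R)-4-benzyl-1,3-oxazolidin-2-one
Product: 5 (4R)-4-benzyl-3-[2-(4-bromo-2-methoxyphenoxy)acetyl]-1,3-oxazolidin-2-one
Conditions: DCC, DMAP (cat.), CH2Cl2, 0 °C → rt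
Reagents that add atoms: none
Why: Carbodiimide-mediated (Steglich-type) N-acylation of the oxazolidinone by an activated aryloxyacetic acid, which leaves the auxiliary stereocentre untouched.

Step 3
Reactants: 5 (4R)-4-benzyl-3-[2-(4-bromo-2-methoxyphenoxy)acetyl]-1,3-oxazolidin-2-one; 6 4-(benzyloxy)-3-methoxybenzaldehyde (O-benzylvanillin)
Product: 9 (4R)-4-benzyl-3-[(2R,3S)-3-[4-(benzyloxy)-3-methoxyphenyl]-2-(4-bromo-2-methoxyphenoxy)-3-hydroxypropanoyl]-1,3-oxazolidin-2-one, via boron enolate 7 (not isolated), via boron aldolate 8 (not isolated)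
Conditions: Bu2BOTf, Et3N, CH2Cl2, −78 → 0 °C; 6, −78 → 0 °C; then pH 7 buffer, MeOH, 30% H2O2, 0 °C
Reagents that add atoms: none
Why: Evans syn-aldol reaction, in which the (Z)-boron enolate reacts through a closed chair transition state on the face left open by the (R)-benzyl group, so that both new centres (2R,3S; the syn = threo relation) are set by the auxiliary.

Step 4
Reactants: 9 syn-aldol imide
Product: 10 (1S,2S)-1-[4-(benzyloxy)-3-methoxyphenyl]-2-(4-bromo-2-methoxyphenoxy)propane-1,3-diol
Conditions: LiBH4, THF, 0 °C → rt; then H2O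
Reagents that add atoms: none
Why: Reductive cleavage of the N-acyloxazolidinone with borohydride gives the primary alcohol without touching either stereocentre (the descriptor at C2 changes only by priority).

Step 5
Reactants: 10 threo-1,3-diol
Product: 11 (4S,5S)-4-[4-(benzyloxy)-3-methoxyphenyl]-5-(4-bromo-2-methoxyphenoxy)-2,2-dimethyl-1,3-dioxane
Conditions: 2,2-dimethoxypropane, PPTS (cat.), CH2Cl2, rt
Reagents that add atoms: 2,2-dimethoxypropane COC(C)(C)OC
Why: Acid-catalysed transacetalisation masks both hydroxy groups in one temporary six-membered ring under conditions too mild to ionise the benzylic C–O bond.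

Step 6
Reactants: 11 bromoaryl dioxane
Product: 14 4-({(4S,5S)-4-[4-(benzyloxy)-3-methoxyphenyl]-2,2-dimethyl-1,3-dioxan-5-yl}oxy)-3-methoxybenzaldehyde, via aryllithium 12 (not isolated), via lithium hemiaminalate 13 (not isolated)
Conditions: n-BuLi, THF, −78 °C; DMF, −78 °C → 0 °C; then H2O
Reagents that add atoms: N,N-dimethylformamide CN(C)C=O
Why: Bromine–lithium exchange followed by formylation with DMF, in which the exchange at −78 °C should outrun any deprotonation, and benzyl ether and acetal are inert.

Step 7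
Reactants: 15 triethyl phosphonoacetate; 16 tert-butyl bromoacetate
Product: 17 4-tert-butyl 1-ethyl 2-(diethoxyphosphoryl)butanedioate (racemic)
Conditions: NaH, THF, 0 °C → rt
Reagents that add atoms: none
Why: SN2 alkylation of the stabilised phosphonoacetate anion; the new centre is lost in the next step and needs no control.

Step 8
Reactants: 17 mixed phosphonosuccinate; 6 4-(benzyloxy)-3-methoxybenzaldehyde
Product: 18 4-tert-butyl 1-ethyl (2E)-2-{[4-(benzyloxy)-3-methoxyphenyl]methylidene}butanedioate
Conditions: NaH, THF, 0 °C → rt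
Reagents that add atoms: none
Why: Horner–Wadsworth–Emmons olefination, which with aromatic aldehydes should place the aryl group trans to the conjugated ester (E).

Step 9
Reactants: 18 benzylidene succinate
Product: 19 tert-butyl (3E)-4-[4-(benzyloxy)-3-methoxyphenyl]-3-(hydroxymethyl)but-3-enoate
Conditions: DIBAL-H (2.2 equiv), CH2Cl2, −78 °C
Reagents that add atoms: none
Why: Chemoselective DIBAL-H ester reduction, in which the ethyl ester is reduced to the allylic alcohol while the bulky tert-butyl ester should resist both hydride and lactonisation at −78 °C.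

Step 10
Reactants: 19 allylic alcohol
Product: 20 tert-butyl (3E)-4-[4-(benzyloxy)-3-methoxyphenyl]-3-{[(tert-butoxycarbonyl)oxy]methyl}but-3-enoate
Conditions: Boc2O, DMAP (10 mol %), CH2Cl2, 0 °C
Reagents that add atoms: di-tert-butyl dicarbonate CC(C)(C)OC(=O)OC(=O)OC(C)(C)C
Why: DMAP-catalysed O-acylation installs a leaving group that will deliver its own base (tert-butoxide) on ionisation.

Step 11
Reactants: 14 aryl aldehyde with protected threo side chain; 20 allylic Boc carbonate (1.5 equiv)
Product: 23 tert-butyl (2S,3S,4E)-4-{[4-(benzyloxy)-3-methoxyphenyl]methylidene}-2-[4-({(4S,5S)-4-[4-(benzyloxy)-3-methoxyphenyl]-2,2-dimethyl-1,3-dioxan-5-yl}oxy)-3-methoxyphenyl]oxolane-3-carboxylate, via Pd-TMM zwitterion 21 (not isolated), via Pd-allyl aldolate 22 (not isolated)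
Conditions: Pd2(dba)3·CHCl3 (2.5 mol %), (S,S,S)-BINOL/trans-2,5-di(2-naphthyl)pyrrolidine phosphoramidite (10 mol %), In(acac)3 (10 mol %), 4 Å MS, toluene, 25 → 45 °C, slow addition of 20
Reagents that add atoms: none
Why: Proposed new method: Pd(0) ionises the allylic Boc carbonate of 20 with loss of CO2, the liberated tert-butoxide removes the ester α-proton that the cationic π-allyl unit acidifies, the ester-stabilised Pd–trimethylenemethane zwitterion 21 adds through its carbanionic carbon (future C3) to the formyl carbon of 14 (future C2), and the alkoxide of aldolate 22 attacks the CH2 terminus of the π-allyl unit anti to Pd, which forms the O1–C5 bond, closes the oxolane and returns Pd(0). The closest known reaction types are the Pd-catalysed (3+2) trimethylenemethane cycloaddition of 2-(silylmethyl)allyl acetates with aryl aldehydes to 2-aryl-4-methyleneoxolanes and the silicon-free generation of acceptor-stabilised trimethylenemethane dipoles from 2-(acceptor-methyl)allyl carbonates for additions to activated C=C and C=N bonds; not yet shown are an aldehyde as acceptor for such a dipole and a dipole that carries an ester and an aryl group at once. The one ring closes by attack of O on the terminal carbon of a π-allyl unit whose central carbon C4 lies in the ring (5-exo-tet on the σ-allyl form), that is an intramolecular Tsuji–Trost etherification and the closure common to all Pd–TMM cycloadditions. C3 is fixed by C–C bond formation on the dipole face remote from the chiral Pd–phosphoramidite fragment and C2 by the aldehyde face that the ligand pocket admits; because the aldol addition is reversible and only the syn-aldolate closes with aryl and ester on opposite ring faces, the 2,3-trans (2S,3S) product should be funnelled out, and the remote dioxane stereocentres should not interfere (catalyst control). The ester-bearing carbon is the nucleophilic site because the ester stabilises the charge and the electron-rich aryl group disfavours charge at C7', closure at CH2 and not at CHAr is favoured by the lower steric demand and the retained styrene conjugation, and chemoselectivity rests on 14 having one electrophilic site and no acidic proton, while slow addition of 20 should hold back self-allylation of the dipole. The E/Z geometry of the benzylidene group is of no consequence because step 12 removes it.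

Step 12
Reactants: 23 benzylidene oxolane ester
Product: 24 tert-butyl (2S,3S,4R)-4-(4-hydroxy-3-methoxybenzyl)-2-[4-({(4S,5S)-4-(4-hydroxy-3-methoxyphenyl)-2,2-dimethyl-1,3-dioxan-5-yl}oxy)-3-methoxyphenyl]oxolane-3-carboxylate
Conditions: H2 (1 atm), 10% Pd/C, EtOAc, rt
Reagents that add atoms: none
Why: Heterogeneous syn-hydrogenation combined with O-benzyl hydrogenolysis, in which the bulky C3 tert-butyl ester, pushed pseudoaxial by allylic 1,3-strain against the benzylidene aryl group, shields its own ring face, so that hydrogen should reach C4 from the face of H-3 and place the new benzyl group cis to the ester (4R), as is known for 2-aryl-4-benzylideneoxolane-3-carboxylates.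

Step 13
Reactants: 24 saturated oxolane ester
Product: 25 {(2S,3R,4R)-4-(4-hydroxy-3-methoxybenzyl)-2-[4-({(4S,5S)-4-(4-hydroxy-3-methoxyphenyl)-2,2-dimethyl-1,3-dioxan-5-yl}oxy)-3-methoxyphenyl]oxolan-3-yl}methanol
Conditions: LiAlH4 (excess), THF, 0 °C → rt; then H2O
Reagents that add atoms: none
Why: LiAlH4 ester reduction, which tolerates free phenols (merely deprotonated) as in the reduction of phenolic lignan lactones and leaves C3 untouched (the descriptor changes only by priority).

Step 14
Reactants: 25 acetonide of the target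
Product: 26 (1S,2S)-1-(4-hydroxy-3-methoxyphenyl)-2-{4-[(2S,3R,4R)-4-(4-hydroxy-3-methoxybenzyl)-3-(hydroxymethyl)oxolan-2-yl]-2-methoxyphenoxy}propane-1,3-diol (target)
Conditions: AcOH–H2O (4:1), rt
Reagents that add atoms: none
Why: Acid-catalysed acetal hydrolysis, in which the strained 2,2-dimethyl-1,3-dioxane cleaves at the acetal carbon under conditions that should be too mild to ionise the benzylic C–O bonds at C2 of the oxolane and C1 of the glycerol unit.

## Compound list

1 | 4-bromo-2-methoxyphenol | COc1cc(Br)ccc1O | starting material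
2 | bromoacetic acid | OC(=O)CBr | starting material
3 | 2-(4-bromo-2-methoxyphenoxy)acetic acid | COc1cc(Br)ccc1OCC(=O)O | intermediate
4 | (R)-4-benzyl-1,3-oxazolidin-2-one | O=C1N[C@H](Cc2ccccc2)CO1 | starting material
5 | (4R)-4-benzyl-3-[2-(4-bromo-2-methoxyphenoxy)acetyl]-1,3-oxazolidin-2-one | COc1cc(Br)ccc1OCC(=O)N2C(=O)OC[C@H]2Cc3ccccc3 | intermediate
6 | 4-(benzyloxy)-3-methoxybenzaldehyde | O=Cc1ccc(OCc2ccccc2)c(OC)c1 | starting material
7 | (Z)-dibutylboron enolate of 5 | CCCCB(CCCC)O/C(=C\Oc1ccc(Br)cc1OC)N2C(=O)OC[C@H]2Cc3ccccc3 | intermediate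
8 | dibutylboron aldolate of 9 | COc1cc(Br)ccc1O[C@@H](C(=O)N2C(=O)OC[C@H]2Cc3ccccc3)[C@@H](OB(CCCC)CCCC)c4ccc(OCc5ccccc5)c(OC)c4 | intermediate
9 | (2R,3S)-syn-aldol imide | COc1cc(Br)ccc1O[C@@H](C(=O)N2C(=O)OC[C@H]2Cc3ccccc3)[C@@H](O)c4ccc(OCc5ccccc5)c(OC)c4 | intermediate
10 | (1S,2S)-1-[4-(benzyloxy)-3-methoxyphenyl]-2-(4-bromo-2-methoxyphenoxy)propane-1,3-diol | COc1cc(Br)ccc1O[C@@H](CO)[C@@H](O)c2ccc(OCc3ccccc3)c(OC)c2 | intermediate
11 | (4S,5S)-4-[4-(benzyloxy)-3-methoxyphenyl]-5-(4-bromo-2-methoxyphenoxy)-2,2-dimethyl-1,3-dioxane | COc1cc(Br)ccc1O[C@H]2COC(C)(C)O[C@H]2c3ccc(OCc4ccccc4)c(OC)c3 | intermediate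
12 | aryllithium from 11 | COc1cc([Li])ccc1O[C@H]2COC(C)(C)O[C@H]2c3ccc(OCc4ccccc4)c(OC)c3 | intermediate
13 | lithium hemiaminalate (DMF adduct of 12) | COc1cc(C(O[Li])N(C)C)ccc1O[C@H]2COC(C)(C)O[C@H]2c3ccc(OCc4ccccc4)c(OC)c3 | intermediate
14 | 4-({(4S,5S)-4-[4-(benzyloxy)-3-methoxyphenyl]-2,2-dimethyl-1,3-dioxan-5-yl}oxy)-3-methoxybenzaldehyde | COc1cc(C=O)ccc1O[C@H]2COC(C)(C)O[C@H]2c3ccc(OCc4ccccc4)c(OC)c3 | intermediate
15 | triethyl phosphonoacetate | CCOC(=O)CP(=O)(OCC)OCC | starting material
16 | tert-butyl bromoacetate | CC(C)(C)OC(=O)CBr | starting material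
17 | 4-tert-butyl 1-ethyl 2-(diethoxyphosphoryl)butanedioate (racemic) | CCOC(=O)C(CC(=O)OC(C)(C)C)P(=O)(OCC)OCC | intermediate
18 | 4-tert-butyl 1-ethyl (2E)-2-{[4-(benzyloxy)-3-methoxyphenyl]methylidene}butanedioate | CCOC(=O)/C(CC(=O)OC(C)(C)C)=C/c1ccc(OCc2ccccc2)c(OC)c1 | intermediate
19 | tert-butyl (3E)-4-[4-(benzyloxy)-3-methoxyphenyl]-3-(hydroxymethyl)but-3-enoate | OC/C(CC(=O)OC(C)(C)C)=C/c1ccc(OCc2ccccc2)c(OC)c1 | intermediate
20 | tert-butyl (3E)-4-[4-(benzyloxy)-3-methoxyphenyl]-3-{[(tert-butoxycarbonyl)oxy]methyl}but-3-enoate | CC(C)(C)OC(=O)OC/C(CC(=O)OC(C)(C)C)=C/c1ccc(OCc2ccccc2)c(OC)c1 | intermediate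
21 | ester-stabilised Pd–trimethylenemethane zwitterion (σ-allyl form, ligand omitted) | CC(C)(C)OC(=O)[CH-]/C(C[Pd+])=C\c1ccc(OCc2ccccc2)c(OC)c1 | intermediate
22 | syn-aldolate with π-allyl-Pd unit (σ-allyl form, ligand omitted) | [O-][C@H](c1ccc(O[C@H]2COC(C)(C)O[C@H]2c3ccc(OCc4ccccc4)c(OC)c3)c(OC)c1)[C@@H](C(=O)OC(C)(C)C)/C(C[Pd+])=C\c5ccc(OCc6ccccc6)c(OC)c5 | intermediate
23 | tert-butyl (2S,3S,4E)-2-aryl-4-benzylideneoxolane-3-carboxylate (full name in step 11) | CC(C)(C)OC(=O)[C@@H]1[C@@H](c2ccc(O[C@H]3COC(C)(C)O[C@H]3c4ccc(OCc5ccccc5)c(OC)c4)c(OC)c2)OC/C1=C/c6ccc(OCc7ccccc7)c(OC)c6 | intermediate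
24 | tert-butyl (2S,3S,4R)-2-aryl-4-(4-hydroxy-3-methoxybenzyl)oxolane-3-carboxylate (full name in step 12) | CC(C)(C)OC(=O)[C@@H]1[C@@H](c2ccc(O[C@H]3COC(C)(C)O[C@H]3c4ccc(O)c(OC)c4)c(OC)c2)OC[C@@H]1Cc5ccc(O)c(OC)c5 | intermediate
25 | acetonide of the target (full name in step 13) | OC[C@@H]1[C@@H](c2ccc(O[C@H]3COC(C)(C)O[C@H]3c4ccc(O)c(OC)c4)c(OC)c2)OC[C@@H]1Cc5ccc(O)c(OC)c5 | intermediate
26 | (1S,2S)-1-(4-hydroxy-3-methoxyphenyl)-2-{4-[(2S,3R,4R)-4-(4-hydroxy-3-methoxybenzyl)-3-(hydroxymethyl)oxolan-2-yl]-2-methoxyphenoxy}propane-1,3-diol | COc1cc(C[C@H]2CO[C@H](c3ccc(O[C@@H](CO)[C@@H](O)c4ccc(O)c(OC)c4)c(OC)c3)[C@H]2CO)ccc1O | target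

## Step count and risks

Total step count: 14. Longest linear sequence: 10 steps (steps 1–6 and 11–14). The donor branch (steps 7–10) runs in parallel.

**1. Step 11.** Self-allylation or oligomerisation of the dipole may outrun its addition to the electron-rich aldehyde. The ligand may give insufficient enantioface control. The ring may also close partly at the aryl-bearing allyl terminus.

The fallback uses only known reactions, sets out from 19 (together with 14) and returns at 25.
- Alcohol 19 is treated with methyl chloroformate and pyridine to give the allylic methyl carbonate F1.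
- The tert-butyl ester is cleaved with TMSOTf/2,6-lutidine to give the carboxylic acid F2.
- The acid is coupled (PivCl, Et3N, LiCl) with commercial (S)-4-benzyl-1,3-oxazolidin-2-one to give the β,γ-unsaturated imide F3.
- An Evans syn-aldol reaction (Bu2BOTf, Et3N) of this imide with 14 sets C2 and C3 under auxiliary control and gives the (2S,3S)-syn-aldol F4.
- Pd(PPh3)4 then closes the same O1–C5 bond by intramolecular Tsuji–Trost etherification to give the oxolane imide F5.
- Hydrogenation over Pd/C gives the saturated bisphenol imide F6, and LiBH4 removes the auxiliary to give 25.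

**2. Step 12.** On the Pd surface the facial selectivity may be poor. The alkene may migrate into conjugation with the ester, with loss of C3. The allylic C5–O bond or the benzylic C2–O bond may be hydrogenolysed.

The fallback sets out from 23 and returns at 24. It separates the two tasks and replaces substrate control by catalyst control. A cationic Ir(I) phosphine–oxazoline complex of the matched ligand enantiomer (H2, CH2Cl2) saturates only the trisubstituted aryl alkene and gives the dibenzyl saturated ester F7. A short transfer hydrogenolysis (Pd/C, cyclohexa-1,4-diene) then removes the two benzyl groups to give 24.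

**3. Step 9.** The tert-butyl ester may be over-reduced, or the aluminium alkoxide may lactonise onto it.

The fallback sets out from 18 and returns at 19. It replaces hydride chemoselectivity by hydrolytic chemoselectivity. LiOH in aqueous THF saponifies only the ethyl ester to give the conjugated acid F8. Isobutyl chloroformate and N-methylmorpholine convert it in the flask into the mixed carbonic anhydride F9. NaBH4 at −15 °C reduces this anhydride to 19 without touching the tert-butyl ester.

## Further compounds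

F1 | step 11 | tert-butyl (3E)-4-[4-(benzyloxy)-3-methoxyphenyl]-3-{[(methoxycarbonyl)oxy]methyl}but-3-enoate | COC(=O)OC/C(CC(=O)OC(C)(C)C)=C/c1ccc(OCc2ccccc2)c(OC)c1
F2 | step 11 | (3E)-4-[4-(benzyloxy)-3-methoxyphenyl]-3-{[(methoxycarbonyl)oxy]methyl}but-3-enoic acid | COC(=O)OC/C(CC(=O)O)=C/c1ccc(OCc2ccccc2)c(OC)c1
F3 | step 11 | (4S)-4-benzyl-3-[(3E)-4-[4-(benzyloxy)-3-methoxyphenyl]-3-{[(methoxycarbonyl)oxy]methyl}but-3-enoyl]-1,3-oxazolidin-2-one | COC(=O)OC/C(CC(=O)N1C(=O)OC[C@@H]1Cc2ccccc2)=C/c3ccc(OCc4ccccc4)c(OC)c3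
F4 | step 11 | (2S,3S)-syn-aldol of F3 with 14 | O[C@H](c1ccc(O[C@H]2COC(C)(C)O[C@H]2c3ccc(OCc4ccccc4)c(OC)c3)c(OC)c1)[C@@H](C(=O)N5C(=O)OC[C@@H]5Cc6ccccc6)/C(COC(=O)OC)=C\c7ccc(OCc8ccccc8)c(OC)c7
F5 | step 11 | (2S,3S,4E)-2-aryl-4-benzylideneoxolane-3-carbonyl imide of (S)-4-benzyloxazolidin-2-one | O=C(N1C(=O)OC[C@@H]1Cc2ccccc2)[C@@H]3[C@@H](c4ccc(O[C@H]5COC(C)(C)O[C@H]5c6ccc(OCc7ccccc7)c(OC)c6)c(OC)c4)OC/C3=C/c8ccc(OCc9ccccc9)c(OC)c8
F6 | step 11 | (2S,3S,4R)-2-aryl-4-(4-hydroxy-3-methoxybenzyl)oxolane-3-carbonyl imide of (S)-4-benzyloxazolidin-2-one | O=C(N1C(=O)OC[C@@H]1Cc2ccccc2)[C@@H]3[C@@H](c4ccc(O[C@H]5COC(C)(C)O[C@H]5c6ccc(O)c(OC)c6)c(OC)c4)OC[C@@H]3Cc7ccc(O)c(OC)c7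
F7 | step 12 | tert-butyl (2S,3S,4R)-4-[4-(benzyloxy)-3-methoxybenzyl]-2-[4-({(4S,5S)-4-[4-(benzyloxy)-3-methoxyphenyl]-2,2-dimethyl-1,3-dioxan-5-yl}oxy)-3-methoxyphenyl]oxolane-3-carboxylate | CC(C)(C)OC(=O)[C@@H]1[C@@H](c2ccc(O[C@H]3COC(C)(C)O[C@H]3c4ccc(OCc5ccccc5)c(OC)c4)c(OC)c2)OC[C@@H]1Cc6ccc(OCc7ccccc7)c(OC)c6
F8 | step 9 | (2E)-2-{[4-(benzyloxy)-3-methoxyphenyl]methylidene}-4-(tert-butoxy)-4-oxobutanoic acid | OC(=O)/C(CC(=O)OC(C)(C)C)=C/c1ccc(OCc2ccccc2)c(OC)c1
F9 | step 9 | mixed isobutyl carbonic anhydride of F8 | CC(C)COC(=O)OC(=O)/C(CC(=O)OC(C)(C)C)=C/c1ccc(OCc2ccccc2)c(OC)c1
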